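The synthesis rests on disconnecting the ring bond C4–C5 (ring: C1 CMe2, C2 CHBr, C3 CH2, C4 CHCl, C5 alkylidene carbon, C6 CHCl; side chain: C7 vinyl CH, C8 CH2Br). It exploits the exocyclic C5=C7 alkene of the cyclohexane ring, whose C7–H is cis to C4: hydrogen-mediated rhodium coupling of a C4 aldehyde with a C5≡C7 alkyne closes the six-membered ring, fixes the Z geometry by syn addition and sets a C4 carbinol for later inversion to chloride in one operation. The precursor is an acyclic oct-6-ynal that already carries both neopentyl halides (C2–Br, C6–Cl) and a silyl-protected C8 oxygen, built from (S)-pantolactone.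

Key step: step 10

Remark: (S)-(+)-pantolactone is assumed to be bought enantiopure (its carbinol carbon is inverted once, in step 1, and becomes C6), and formaldehyde is used as the monomer obtained by heating paraformaldehyde.

Step 1
Reactants: 1 (S)-(+)-pantolactone [(3S)-3-hydroxy-4,4-dimethyloxolan-2-one]
Product: 3 (3R)-3-chloro-4,4-dimethyloxolan-2-one, via pantolactone triflate 2 (not isolated)
Conditions: Tf2O, 2,6-lutidine, CH2Cl2, −78 → 0 °C; then Bu4NCl, 0 °C → rt
Reagents that add atoms: tetrabutylammonium chloride, CCCC[N+](CCCC)(CCCC)CCCC.[Cl-]; trifluoromethanesulfonic anhydride, O=S(=O)(OS(=O)(=O)C(F)(F)F)C(F)(F)F (to intermediate 2 only)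
Why: O-Triflation and SN2 displacement by chloride: substitution at this neopentyl carbon is feasible because the adjacent lactone carbonyl accelerates backside attack while the lack of β-hydrogens excludes elimination, and the inversion converts the (S)-carbinol into the (R)-chloride that becomes C6 of the target.

Step 2
Reactants: 3 (3R)-3-chloro-4,4-dimethyloxolan-2-one
Product: 4 (3R)-3-chloro-4,4-dimethyloxolan-2-ol (lactol, mixture of anomers)
Conditions: i-Bu2AlH (1.1 equiv), CH2Cl2, −78 °C; aq. KNaC4H4O6 (potassium sodium tartrate)
Reagents that add atoms: none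
Why: Half-reduction of a γ-lactone with i-Bu2AlH at −78 °C stops at the lactol oxidation level, and hydride does not touch the secondary C–Cl bond, so the C6 configuration is retained.

Step 3
Reactants: 4 (3R)-3-chloro-4,4-dimethyloxolan-2-ol; 5 dimethyl (1-diazo-2-oxopropyl)phosphonate
Product: 7 (3S)-3-chloro-2,2-dimethylpent-4-yn-1-ol, via open-chain hydroxy aldehyde 6 (not isolated)
Conditions: K2CO3, MeOH, 0 °C → rt
Reagents that add atoms: dimethyl (1-diazo-2-oxopropyl)phosphonate, COP(=O)(OC)C(=[N+]=[N-])C(C)=O
Why: Ohira–Bestmann (Seyferth–Gilbert) homologation: methanolysis of 5 releases the diazomethylphosphonate anion, which olefinates the aldehyde of the ring-opened form 6 in Horner–Wadsworth–Emmons fashion and loses nitrogen to give the terminal alkyne (C5≡C7); the mildly basic, cold conditions are those under which α-heteroatom-substituted aldehydes normally keep their configuration, so C6 is carried through unchanged.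

Step 4
Reactants: 7 (3S)-3-chloro-2,2-dimethylpent-4-yn-1-ol
Product: 8 (3S)-3-chloro-2,2-dimethylpent-4-ynal
Conditions: Dess–Martin periodinane, CH2Cl2, 0 °C → rt
Reagents that add atoms: none
Why: Dess–Martin oxidation of the primary neopentyl alcohol gives an aldehyde (C2) with no α-hydrogen, so neither epimerisation nor loss of HCl is possible, and the alkyne and chloride are inert to the periodinane; the volatile product is carried on as a solution.

Step 5
Reactants: 8 (3S)-3-chloro-2,2-dimethylpent-4-ynal; 9 allylboronic acid pinacol ester
Product: 10 (4R,6S)-6-chloro-5,5-dimethyloct-1-en-7-yn-4-ol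
Conditions: (R)-TRIP [(R)-3,3'-bis(2,4,6-triisopropylphenyl)-1,1'-binaphthyl-2,2'-diyl hydrogen phosphate] (5 mol %), toluene, −30 °C; then H2O
Reagents that add atoms: allylboronic acid pinacol ester, C=CCB1OC(C)(C)C(C)(C)O1
Why: Chiral phosphoric acid catalysed allylboration through a closed chair-like six-membered transition state: the (R)-configured catalyst directs allyl transfer to the Re face of the aldehyde (reagent control, the remote C6 centre contributing little), which sets C2 as the (R)-carbinol needed for the later inversion, and any C2 epimer would be a diastereomer removable by chromatography.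

Step 6
Reactants: 10 (4R,6S)-6-chloro-5,5-dimethyloct-1-en-7-yn-4-ol
Product: 12 (4S,6S)-4-bromo-6-chloro-5,5-dimethyloct-1-en-7-yne, via secondary triflate 11 (not isolated)
Conditions: Tf2O, 2,6-lutidine, CH2Cl2, −78 → −40 °C; then Bu4NBr, −40 → 0 °C
Reagents that add atoms: tetrabutylammonium bromide, CCCC[N+](CCCC)(CCCC)CCCC.[Br-]; trifluoromethanesulfonic anhydride, O=S(=O)(OS(=O)(=O)C(F)(F)F)C(F)(F)F (to intermediate 11 only)
Why: Sulfonate activation and SN2 displacement with bromide, which inverts C2 to the (S)-bromide of the target; generating the triflate cold and consuming it at once with a soluble, non-basic bromide lets substitution at this hindered neopentyl carbon compete with elimination towards C3, and the electron-withdrawing chloro(alkynyl)methyl group on C1 disfavours ionisation and methyl migration.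

Step 7
Reactants: 12 (4S,6S)-4-bromo-6-chloro-5,5-dimethyloct-1-en-7-yne; 13 formaldehyde
Product: 15 (4S,6S)-6-bromo-4-chloro-5,5-dimethylnon-8-en-2-yn-1-ol, via lithium acetylide 14 (not isolated)
Conditions: n-BuLi (1.0 equiv), THF, −78 °C; CH2O (gas, from cracked paraformaldehyde), −78 → −20 °C; aq. NH4Cl
Reagents that add atoms: formaldehyde, C=O; n-butyllithium, [Li]CCCC (lithium to intermediate 14 only)
Why: Deprotonation of the terminal alkyne and 1,2-addition of the lithium acetylide to monomeric formaldehyde (hydroxymethylation) installs C8; the alkyne C–H is by far the most acidic site, and at −78 °C neither the propargylic chloride nor the hindered secondary bromide is attacked.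

Step 8
Reactants: 15 (4S,6S)-6-bromo-4-chloro-5,5-dimethylnon-8-en-2-yn-1-ol
Product: 16 tert-butyl{[(4S,6S)-6-bromo-4-chloro-5,5-dimethylnon-8-en-2-yn-1-yl]oxy}dimethylsilane
Conditions: TBSCl, imidazole, CH2Cl2, 0 °C → rt
Reagents that add atoms: tert-butyldimethylsilyl chloride, CC(C)(C)[Si](C)(C)Cl
Why: Imidazole-promoted silylation of a primary alcohol with TBSCl, a neutral and routine protection that leaves both secondary halides untouched and masks C8–OH for the later selective C4 chlorination.

Step 9
Reactants: 16 tert-butyl{[(4S,6S)-6-bromo-4-chloro-5,5-dimethylnon-8-en-2-yn-1-yl]oxy}dimethylsilane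
Product: 18 (3S,5S)-3-bromo-8-(tert-butyldimethylsilyloxy)-5-chloro-4,4-dimethyloct-6-ynal, via ozonide 17 (not isolated)
Conditions: O3, CH2Cl2, −78 °C (Sudan Red 7B end point); then PPh3, −78 °C → rt; short silica plug
Reagents that add atoms: ozone, [O-][O+]=O
Why: Ozonolysis with reductive work-up cleaves the electron-rich terminal alkene much faster than the electron-poor internal alkyne (the dye marks the end point), and the neutral phosphine reduction followed by a quick silica plug removes phosphorus residues without exposing the β-bromo aldehyde to base that would eliminate HBr.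

Step 10
Reactants: 18 (3S,5S)-3-bromo-8-(tert-butyldimethylsilyloxy)-5-chloro-4,4-dimethyloct-6-ynal
Product: 19 (1R,3S,5S)-5-bromo-2-[(2Z)-2-(tert-butyldimethylsilyloxy)ethylidene]-3-chloro-4,4-dimethylcyclohexan-1-ol (C4 hydroxyl equatorial, cis to bromine)
Conditions: H2 (1 atm), Rh(cod)2OTf (5 mol %), 2,2'-bis(diphenylphosphino)-1,1'-biphenyl (BIPHEP, 5 mol %), 2-naphthoic acid (10 mol %), ClCH2CH2Cl, 25 → 45 °C
Reagents that add atoms: none
Why: Cationic monovalent rhodium binds the alkyne and the aldehyde and couples them oxidatively to an oxarhodacyclopentene, which forms the C4–C5 bond, and acid-assisted hydrogenolysis then replaces the Rh–C7 bond by C7–H with retention, so that C4 and H are delivered syn across C5≡C7 and the alkene is Z (C8 cis to C6). The closest known reaction type is the hydrogen-mediated rhodium-catalysed reductive cyclisation of acetylenic aldehydes to 2-alkylidenecycloalkanols. The cyclohexane ring closes in a 6-exo-dig mode (C4 onto C5, with C7 remaining outside the ring). The new stereocentre C4 is controlled by the substrate: in the chair-like transition state C2–Br is equatorial and C6–Cl axial, which avoids allylic 1,3-strain with the C8 arm that ends up cis to C6, and the nearly planar metallacycle holds the C4–O bond in the plane of the nascent alkene, that is equatorial and cis to bromine, giving the (R)-carbinol at C4. The step needs chemoselectivity for oxidative coupling over plain hydrogenation of the alkyne, over ionisation of the propargylic C6–Cl bond at the metal and over loss of HBr from the β-bromo aldehyde; the base-free, weakly acidic medium, the neopentyl shielding of both halides and the gem-dimethyl group that preorganises the chain for closure should secure it.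

Step 11
Reactants: 19 (1R,3S,5S)-5-bromo-2-[(2Z)-2-(tert-butyldimethylsilyloxy)ethylidene]-3-chloro-4,4-dimethylcyclohexan-1-ol
Product: 20 tert-butyl{[(2Z)-2-[(2S,4S,6S)-4-bromo-2,6-dichloro-3,3-dimethylcyclohexylidene]ethyl]oxy}dimethylsilane
Conditions: PPh3, Cl3CC(O)CCl3, CH2Cl2, −20 → 0 °C
Reagents that add atoms: hexachloroacetone, O=C(C(Cl)(Cl)Cl)C(Cl)(Cl)Cl
Why: Appel-type deoxychlorination with PPh3 and hexachloroacetone, the reagent pair known to convert allylic alcohols into chlorides with inversion and without allylic transposition; chloride displaces the activated equatorial C4–O bond from the opposite face, which gives the axial (S)-chloride cis to C6–Cl, while the silyl ether is not attacked at this temperature.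

Step 12
Reactants: 20 tert-butyl{[(2Z)-2-[(2S,4S,6S)-4-bromo-2,6-dichloro-3,3-dimethylcyclohexylidene]ethyl]oxy}dimethylsilane
Product: 21 (2S,4S,6S)-6-bromo-3-[(2Z)-2-bromoethylidene]-2,4-dichloro-1,1-dimethylcyclohexane (CNP0156384.1)
Conditions: Ph3PBr2, CH2Cl2, 0 °C → rt
Reagents that add atoms: dibromotriphenylphosphorane, BrP(Br)(c1ccccc1)(c1ccccc1)c1ccccc1
Why: Dibromotriphenylphosphorane converts silyl ethers directly into bromides (silicon is transferred to bromide and the resulting oxyphosphonium is displaced by SN2 at the unhindered primary allylic C8); SN2' attack at the fully substituted C5 is blocked, the two flanking C–Cl bonds disfavour an allyl cation, and so the Z alkene and the C4 chloride should persist.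

Compound list
1 | (S)-(+)-pantolactone, (3S)-3-hydroxy-4,4-dimethyloxolan-2-one | CC1(C)COC(=O)[C@H]1O | starting material
2 | (3S)-4,4-dimethyl-2-oxooxolan-3-yl trifluoromethanesulfonate (pantolactone triflate) | CC1(C)COC(=O)[C@H]1OS(=O)(=O)C(F)(F)F | intermediate
3 | (3R)-3-chloro-4,4-dimethyloxolan-2-one | CC1(C)COC(=O)[C@@H]1Cl | intermediate
4 | (3R)-3-chloro-4,4-dimethyloxolan-2-ol (anomeric mixture) | CC1(C)COC(O)[C@@H]1Cl | intermediate
5 | dimethyl (1-diazo-2-oxopropyl)phosphonate | COP(=O)(OC)C(=[N+]=[N-])C(C)=O | starting material
6 | (2R)-2-chloro-4-hydroxy-3,3-dimethylbutanal (open form of 4) | OCC(C)(C)[C@@H](Cl)C=O | intermediate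
7 | (3S)-3-chloro-2,2-dimethylpent-4-yn-1-ol | OCC(C)(C)[C@@H](Cl)C#C | intermediate
8 | (3S)-3-chloro-2,2-dimethylpent-4-ynal | O=CC(C)(C)[C@@H](Cl)C#C | intermediate
9 | allylboronic acid pinacol ester | C=CCB1OC(C)(C)C(C)(C)O1 | starting material
10 | (4R,6S)-6-chloro-5,5-dimethyloct-1-en-7-yn-4-ol | C=CC[C@@H](O)C(C)(C)[C@@H](Cl)C#C | intermediate
11 | (4R,6S)-6-chloro-5,5-dimethyloct-1-en-7-yn-4-yl trifluoromethanesulfonate | C=CC[C@@H](OS(=O)(=O)C(F)(F)F)C(C)(C)[C@@H](Cl)C#C | intermediate
12 | (4S,6S)-4-bromo-6-chloro-5,5-dimethyloct-1-en-7-yne | C=CC[C@H](Br)C(C)(C)[C@@H](Cl)C#C | intermediate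
13 | formaldehyde (monomer from paraformaldehyde) | C=O | starting material
14 | [(3S,5S)-5-bromo-3-chloro-4,4-dimethyloct-7-en-1-yn-1-yl]lithium | C=CC[C@H](Br)C(C)(C)[C@@H](Cl)C#C[Li] | intermediate
15 | (4S,6S)-6-bromo-4-chloro-5,5-dimethylnon-8-en-2-yn-1-ol | C=CC[C@H](Br)C(C)(C)[C@@H](Cl)C#CCO | intermediate
16 | tert-butyl{[(4S,6S)-6-bromo-4-chloro-5,5-dimethylnon-8-en-2-yn-1-yl]oxy}dimethylsilane | C=CC[C@H](Br)C(C)(C)[C@@H](Cl)C#CCO[Si](C)(C)C(C)(C)C | intermediate
17 | 3-[(2S,4S)-2-bromo-7-(tert-butyldimethylsilyloxy)-4-chloro-3,3-dimethylhept-5-yn-1-yl]-1,2,4-trioxolane (ozonide, mixture at the ring carbon) | O1OC(C[C@H](Br)C(C)(C)[C@@H](Cl)C#CCO[Si](C)(C)C(C)(C)C)OC1 | intermediate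
18 | (3S,5S)-3-bromo-8-(tert-butyldimethylsilyloxy)-5-chloro-4,4-dimethyloct-6-ynal | CC(C)([C@@H](Br)CC=O)[C@@H](Cl)C#CCO[Si](C)(C)C(C)(C)C | intermediate
19 | (1R,3S,5S)-5-bromo-2-[(2Z)-2-(tert-butyldimethylsilyloxy)ethylidene]-3-chloro-4,4-dimethylcyclohexan-1-ol | CC1(C)[C@@H](Br)C[C@@H](O)/C(=C/CO[Si](C)(C)C(C)(C)C)[C@@H]1Cl | intermediate
20 | tert-butyl{[(2Z)-2-[(2S,4S,6S)-4-bromo-2,6-dichloro-3,3-dimethylcyclohexylidene]ethyl]oxy}dimethylsilane | CC1(C)[C@@H](Br)C[C@H](Cl)/C(=C/CO[Si](C)(C)C(C)(C)C)[C@@H]1Cl | intermediate
21 | (2S,4S,6S)-6-bromo-3-[(2Z)-2-bromoethylidene]-2,4-dichloro-1,1-dimethylcyclohexane | CC1(C)[C@@H](Br)C[C@H](Cl)/C(=C/CBr)[C@@H]1Cl | target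

Total step count: 12. Longest linear sequence: 12 steps, from 1 to 21.

Steps most likely to fail

Step 10 (key step). The catalyst may simply hydrogenate the alkyne, may ionise the propargylic C6–Cl bond at the metal, or may show weak facial control at C4; the aldehyde may also lose HBr before it cyclises. The fallback sets out from ynal 18 and uses the silane-terminated nickel manifold that is established for acetylenic aldehydes: Ni(cod)2 (10 mol %), PBu3 (20 mol %) and Et3SiH in THF at 0 °C → rt. Oxidative cyclisation at zerovalent nickel followed by σ-bond metathesis with the silane forms the same C4–C5 bond with the same syn geometry and should give the C4 triethylsilyl ether F1. Selective methanolysis of this secondary triethylsilyl ether (PPTS, MeOH, 0 °C), which leaves the primary tert-butyldimethylsilyl ether in place, comes back to the route at alcohol 19.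

Step 6. Substitution at the neopentyl C2 may be too slow, so that elimination towards C3 (giving a conjugated diene) or ionisation of the triflate with methyl shift or alkene participation takes over. The fallback sets out from alcohol 10 and changes the activation from a sulfonate ester to an alkoxyphosphonium salt under Appel conditions (CBr4, P(n-C8H17)3, toluene, 60 °C). Bromide then attacks within a non-ionising ion pair, again with inversion, and the sequence comes back to the route at bromide 12 without passing through any compound outside the list.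

Step 3. Ring opening of the gem-dimethyl lactol may be slow in basic methanol, which would leave time for enolisation of the α-chloro aldehyde (erosion of the C6 configuration) or for loss of chloride through the hemiacetal alkoxide. The fallback sets out from lactol 4 and avoids the protic base altogether by a Corey–Fuchs sequence: neutral dibromomethylenation (CBr4, PPh3, Zn, CH2Cl2, rt) should give the dibromoalkene F2, and n-BuLi (3 equiv, THF, −78 °C; aq. NH4Cl) would convert it through bromine–lithium exchange and rearrangement into the terminal alkyne, coming back to the route at alkynol 7.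

Further compounds
F1 | step 10 | triethyl{[(1R,3S,5S)-5-bromo-2-[(2Z)-2-(tert-butyldimethylsilyloxy)ethylidene]-3-chloro-4,4-dimethylcyclohexyl]oxy}silane | CC1(C)[C@@H](Br)C[C@@H](O[Si](CC)(CC)CC)/C(=C/CO[Si](C)(C)C(C)(C)C)[C@@H]1Cl
F0 | step 6 | none | none
F2 | step 3 | (3S)-5,5-dibromo-3-chloro-2,2-dimethylpent-4-en-1-ol | OCC(C)(C)[C@@H](Cl)C=C(Br)Br
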